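**Remark (assumption):** the SMILES is read as the ent‑labdane (5R,6R,8S,9S,10R), the mirror image of the sclareol‑type core, so natural labdanes are not used; atom labels below are labdane numbers (C1–C10 decalin, C11–C16 side chain, C17 on C8, C18/C19 on C4, C20 on C10).

## Retrosynthetic overview

1. Endgame: C13=C14 by Horner–Wadsworth–Emmons on the C13 methyl ketone; C5–H/C6–OH by hydroboration of C5=C6 and C8–OH by Markovnikov hydration of C8=C17, both from the face opposite to the axial C20 methyl.
2. Ring B: closed at C7–C8 by a palladium‑ene (allyl‑to‑vinyl) cyclisation of a ring A tertiary allylic acetate (C5(OAc)–C6H=C7H2) onto the C9 vinyl group, giving the 5,8(17)‑diene.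
3. Enabling feature: C5 of ring A lies between the quaternary carbons C4 and C10, so the η3‑allyl over C5–C6–C7 has no β‑hydrogen and can only bond through C7; C9, one bond out from C10, holds the vinyl acceptor in a 6‑exo position.
4. C9/C10 pair: anionic oxy‑Cope rearrangement of an (R)‑homoallylic carbinol made from β‑cyclocitral; the carbinol carbon is then excised by enol ether ozonolysis to leave the C5 ketone.
5. Ring order: ring A is bought (β‑cyclocitral); ring B is the only ring formed, in step 7.

Key step: step 7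

## Route

Step 1
Reactants: 1 β‑cyclocitral; 2 allenylboronic acid pinacol ester
Product: 4 (1R)-1-(2,6,6-trimethylcyclohex-1-en-1-yl)but-3-yn-1-ol, via boronate ester 3 (not isolated)
Conditions: (R)-TRIP phosphoric acid [(R)-3,3′-bis(2,4,6-triisopropylphenyl)-1,1′-binaphthyl-2,2′-diyl hydrogen phosphate] (10 mol %), 4 Å MS, toluene, 0 °C to rt; aq. NaHCO3
Reagents that add atoms: allenylboronic acid pinacol ester (2), C=C=CB1OC(C)(C)C(C)(C)O1
Why: Chiral phosphoric acid catalysed propargylboration of an aldehyde (SE2′ transfer from the allenylboronate through a closed six‑membered transition state); the (R)‑acid, which binds the boronate oxygen and the formyl hydrogen, should direct the propargyl group to the Re face as it does for aryl aldehydes and so set the (R)‑carbinol that later controls C9 and C10.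

Step 2
Reactants: 4 (1R)-1-(2,6,6-trimethylcyclohex-1-en-1-yl)but-3-yn-1-ol; 5 2-(2-bromoethyl)-2-methyl-1,3-dioxolane
Product: 7 (1R)-6-(2-methyl-1,3-dioxolan-2-yl)-1-(2,6,6-trimethylcyclohex-1-en-1-yl)hex-3-yn-1-ol, via dilithio species 6 (not isolated)
Conditions: n-BuLi (2.1 equiv), THF, −78 to 0 °C; then 5, DMPU, NaI (cat.), 0 °C to rt; H2O
Reagents that add atoms: 2-(2-bromoethyl)-2-methyl-1,3-dioxolane (5), CC1(CCBr)OCCO1
Why: SN2 alkylation of the alkynyllithium terminus of the alkoxide–acetylide dianion by a primary bromide (the aggregated alkoxide reacts more slowly in THF/DMPU); no stereocenter is affected.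

Step 3
Reactants: 7 (1R)-6-(2-methyl-1,3-dioxolan-2-yl)-1-(2,6,6-trimethylcyclohex-1-en-1-yl)hex-3-yn-1-ol
Product: 8 (1R,3E)-6-(2-methyl-1,3-dioxolan-2-yl)-1-(2,6,6-trimethylcyclohex-1-en-1-yl)hex-3-en-1-ol
Conditions: Na, liq. NH3/THF, −33 °C; solid NH4Cl
Reagents that add atoms: none
Why: Dissolving‑metal (Birch‑type) reduction of the internal alkyne, in which the vinyl radical anion adopts the trans arrangement before protonation, should give the (E)‑olefin, while the tetrasubstituted ring olefin, the alkoxide and the ketal are inert.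

Step 4
Reactants: 8 (1R,3E)-6-(2-methyl-1,3-dioxolan-2-yl)-1-(2,6,6-trimethylcyclohex-1-en-1-yl)hex-3-en-1-ol
Product: 11 tert-butyldimethylsilyl (E)-enol ether of (2S)-2-[(3R)-5-(2-methyl-1,3-dioxolan-2-yl)pent-1-en-3-yl]-2,6,6-trimethylcyclohexane-1-carbaldehyde, via potassium alkoxide 9 (not isolated), via potassium enolate 10 (not isolated)
Conditions: KH (3 equiv), 18-crown-6 (1.1 equiv), THF, 0 to 45 °C; then TBSCl, −78 °C to rt
Reagents that add atoms: tert-butyldimethylsilyl chloride, CC(C)(C)[Si](C)(C)Cl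
Why: Anionic oxy‑Cope rearrangement ([3,3]-sigmatropic) through a chair in which the oxido group is equatorial (an axial oxido would be 1,3‑diaxial to the Z‑methyl C20 on the ring olefin terminus) and the E‑chain is equatorial, so that the (R)‑carbinol configuration is relayed to quaternary C10 and to C9 together; the aldehyde enolate is then silylated on oxygen.

Step 5
Reactants: 11 tert-butyldimethylsilyl (E)-enol ether
Product: 14 (2S)-2-[(3R)-5-(2-methyl-1,3-dioxolan-2-yl)pent-1-en-3-yl]-2,6,6-trimethylcyclohexan-1-one, via primary ozonide 12 (not isolated), via carbonyl oxide 13 (not isolated)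
Conditions: O3 (1.0 equiv, titrated CH2Cl2 solution), CH2Cl2, −78 °C; then Me2S, −78 °C to rt
Reagents that add atoms: ozone, [O-][O+]=O
Why: Ozonolysis, selective with one equivalent of ozone for the electron‑rich silyl enol ether over the monosubstituted vinyl group, excises the former carbinol carbon as silyl formate and leaves the C5 ketone, whose neighbours C4 and C10 carry no hydrogen so that nothing can epimerise.

Step 6
Reactants: 14 (2S)-2-[(3R)-5-(2-methyl-1,3-dioxolan-2-yl)pent-1-en-3-yl]-2,6,6-trimethylcyclohexan-1-one; 15 vinylmagnesium bromide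
Product: 17 (2S)-1-ethenyl-2-[(3R)-5-(2-methyl-1,3-dioxolan-2-yl)pent-1-en-3-yl]-2,6,6-trimethylcyclohexyl acetate (C1 epimers), via magnesium alkoxide 16 (not isolated)
Conditions: 15 (3 equiv), LaCl3·2LiCl (0.3 equiv), THF, 0 °C to rt; then Ac2O, DMAP (cat.), 0 °C to rt
Reagents that add atoms: vinylmagnesium bromide (15), C=C[Mg]Br; acetic anhydride, CC(=O)OC(C)=O
Why: Lanthanum‑promoted 1,2‑addition of a vinyl Grignard reagent to a ketone that cannot enolise and that this reagent cannot reduce, followed by O‑acetylation of the alkoxide in the same flask; the new C5 center is formed without control and is erased on ionisation in step 7.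

Step 7
Reactants: 17 tertiary allylic acetate
Product: 20 2-{2-[(1R,8aS)-5,5,8a-trimethyl-2-methylidene-1,2,3,5,6,7,8,8a-octahydronaphthalen-1-yl]ethyl}-2-methyl-1,3-dioxolane, via allylpalladium acetate 18 (not isolated), via alkylpalladium acetate 19 (not isolated)
Conditions: Pd2(dba)3 (5 mol %), PPh3 (20 mol %), NaOAc (0.5 equiv), 1,4-dioxane, 80 °C
Reagents that add atoms: none
Why: Proposed new method: Zerovalent palladium ionises the tertiary allylic acetate to an η3‑allyl complex over C5–C6–C7 which, because C5 is flanked by the quaternary C4 and C10, has no β‑hydrogen and cannot collapse to a diene; the C9 vinyl group then coordinates and inserts into the Pd–C7 bond, and β‑hydride elimination from C8, the only β‑position of the resulting primary alkylpalladium, releases the exocyclic C8=C17 olefin and HPdOAc, which returns the catalyst. The closest known reaction type is the palladium‑ene cyclisation of allylic acetates onto tethered olefins (equivalently a 6‑exo Heck‑type carbopalladation); what is new is that the allyl unit bonds through the terminus remote from the tether, so that its double bond ends up inside the new ring as C5=C6. Ring B is closed in the 6‑exo‑trig mode with respect to the vinyl acceptor. No new stereocenter results (the transient C8 center is destroyed on elimination) and C9 and C10 are untouched, but the two olefins formed are the handles from which C5, C6 and C8 are set. The step needs C7 rather than C5 to bond and exo rather than endo insertion, which the substrate secures because bonding through C5 would build a cyclobutane at a doubly neopentyl carbon and because the vinyl group is held by the short C5–C10–C9 tether. It also needs the allyl isomer with C10 anti and the palladium on the face of C9, which acetate return and η3–η1–η3 exchange through the CH2 terminus should supply, and it needs the exocyclic olefin not to migrate, for which buffered conditions and a short reaction time are chosen.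

Step 8
Reactants: 20 5,8(17)-diene ketal
Product: 22 (1S,2S,8aS)-1-[2-(2-methyl-1,3-dioxolan-2-yl)ethyl]-2,5,5,8a-tetramethyl-1,2,3,5,6,7,8,8a-octahydronaphthalen-2-ol, via organomercurial 21 (not isolated)
Conditions: Hg(OAc)2 (1.1 equiv), NaOAc, THF/H2O (1:1), 0 °C to rt; then 3 M NaOH, NaBH4, 0 °C
Reagents that add atoms: water, O
Why: Oxymercuration–demercuration (Markovnikov hydration), chemoselective for the exposed 1,1‑disubstituted C8=C17 olefin over the C5=C6 olefin buried between C4 and C10; water should open the mercurinium ion at C8 from the face opposite to the axial C20 methyl (the 1,3‑diaxial approach is blocked), giving the equatorial hydroxyl and axial C17 methyl, as in the oxymercuration of labd‑8(17)‑enes.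

Step 9
Reactants: 22 C8 tertiary alcohol with C5=C6 olefin
Product: 24 (1R,3S,4S,4aR,8aR)-4-[2-(2-methyl-1,3-dioxolan-2-yl)ethyl]-3,4a,8,8-tetramethyldecahydronaphthalene-1,3-diol, via alkylborane 23 (not isolated)
Conditions: BH3·THF (5 equiv), THF, 0 to 45 °C; then 3 M NaOH, 30% H2O2, 0 to 45 °C
Reagents that add atoms: hydrogen peroxide, OO
Why: Hydroboration–oxidation (syn, anti‑Markovnikov) of the trisubstituted C5=C6 olefin from the face opposite to the two axial methyl groups on C4 and C10, possibly assisted by delivery from the C8 alkoxyborane on that same face, places hydrogen on C5 and boron, then hydroxyl with retention, on C6, giving the trans‑decalin with an equatorial C6 hydroxyl as known for 4,4‑dimethyl‑5‑ene steroids.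

Step 10
Reactants: 24 diol ketal
Product: 25 4-[(1S,2S,4R,4aR,8aR)-2,4-dihydroxy-2,5,5,8a-tetramethyldecahydronaphthalen-1-yl]butan-2-one
Conditions: PPTS (0.2 equiv), acetone/H2O (9:1), 45 °C
Reagents that add atoms: water, O
Why: Acid‑catalysed ketal hydrolysis under mild, wet conditions that should not dehydrate the tertiary C8 alcohol or touch the stereocenters.

Step 11
Reactants: 25 dihydroxy methyl ketone; 26 trimethyl phosphonoacetate
Product: 27 methyl (2E)-5-[(1S,2S,4R,4aR,8aR)-2,4-dihydroxy-2,5,5,8a-tetramethyldecahydronaphthalen-1-yl]-3-methylpent-2-enoate (target, CNP0289884.1)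
Conditions: NaH (4 equiv), 26 (3 equiv), THF, 0 to 50 °C
Reagents that add atoms: trimethyl phosphonoacetate (26), COC(=O)CP(=O)(OC)OC
Why: Horner–Wadsworth–Emmons olefination of the methyl ketone, which should favour the (E)‑trisubstituted enoate (ester opposite to the longer chain) as with related 8‑hydroxy‑13‑oxo labdane methyl ketones, the minor Z isomer being removed by chromatography.

## Compound list

1 | β‑cyclocitral (2,6,6-trimethylcyclohex-1-ene-1-carbaldehyde) | CC1=C(C=O)C(C)(C)CCC1 | starting material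
2 | allenylboronic acid pinacol ester | C=C=CB1OC(C)(C)C(C)(C)O1 | starting material
3 | O‑pinacolboryl ether of 4 (boronate ester) | C#CC[C@@H](OB1OC(C)(C)C(C)(C)O1)C1=C(C)CCCC1(C)C | intermediate
4 | (1R)-1-(2,6,6-trimethylcyclohex-1-en-1-yl)but-3-yn-1-ol | C#CC[C@@H](O)C1=C(C)CCCC1(C)C | intermediate
5 | 2-(2-bromoethyl)-2-methyl-1,3-dioxolane | CC1(CCBr)OCCO1 | starting material
6 | dilithium alkoxide–acetylide of 4 | [Li]C#CC[C@@H](O[Li])C1=C(C)CCCC1(C)C | intermediate
7 | (1R)-6-(2-methyl-1,3-dioxolan-2-yl)-1-(2,6,6-trimethylcyclohex-1-en-1-yl)hex-3-yn-1-ol | CC1(CCC#CC[C@@H](O)C2=C(C)CCCC2(C)C)OCCO1 | intermediate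
8 | (1R,3E)-6-(2-methyl-1,3-dioxolan-2-yl)-1-(2,6,6-trimethylcyclohex-1-en-1-yl)hex-3-en-1-ol | CC1(CC/C=C/C[C@@H](O)C2=C(C)CCCC2(C)C)OCCO1 | intermediate
9 | potassium alkoxide of 8 | CC1(CC/C=C/C[C@@H]([O-])C2=C(C)CCCC2(C)C)OCCO1.[K+] | intermediate
10 | potassium (E)-enolate of the rearranged aldehyde (C10 S, C9 R) | CC1(OCCO1)CC[C@H](C=C)[C@]1(C)CCCC(C)(C)/C1=C\[O-].[K+] | intermediate
11 | tert-butyldimethylsilyl (E)-enol ether of (2S)-2-[(3R)-5-(2-methyl-1,3-dioxolan-2-yl)pent-1-en-3-yl]-2,6,6-trimethylcyclohexane-1-carbaldehyde | CC1(OCCO1)CC[C@H](C=C)[C@]1(C)CCCC(C)(C)/C1=C\O[Si](C)(C)C(C)(C)C | intermediate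
12 | primary ozonide (1,2,3-trioxolane) of 11 | CC1(OCCO1)CC[C@H](C=C)[C@]1(C)CCCC(C)(C)C12OOOC2O[Si](C)(C)C(C)(C)C | intermediate
13 | carbonyl oxide at C5 | CC1(OCCO1)CC[C@H](C=C)[C@]1(C)CCCC(C)(C)C1=[O+][O-] | intermediate
14 | (2S)-2-[(3R)-5-(2-methyl-1,3-dioxolan-2-yl)pent-1-en-3-yl]-2,6,6-trimethylcyclohexan-1-one | CC1(OCCO1)CC[C@H](C=C)[C@]1(C)CCCC(C)(C)C1=O | intermediate
15 | vinylmagnesium bromide | C=C[Mg]Br | starting material
16 | bromomagnesium alkoxide of the tertiary allylic alcohol (C5 epimers) | CC1(OCCO1)CC[C@H](C=C)[C@]1(C)CCCC(C)(C)C1(O[Mg]Br)C=C | intermediate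
17 | (2S)-1-ethenyl-2-[(3R)-5-(2-methyl-1,3-dioxolan-2-yl)pent-1-en-3-yl]-2,6,6-trimethylcyclohexyl acetate (C1 epimers) | CC1(OCCO1)CC[C@H](C=C)[C@]1(C)CCCC(C)(C)C1(OC(C)=O)C=C | intermediate
18 | η3‑allylpalladium acetate over C5–C6–C7 (phosphines omitted; drawn in the C7‑bound η1 form) | CC1(OCCO1)CC[C@H](C=C)[C@]1(C)CCCC(C)(C)C1=CC[Pd]OC(C)=O | intermediate
19 | primary alkylpalladium acetate at C17 after insertion (phosphines omitted; C8 unspecified) | CC1(OCCO1)CC[C@H]2[C@]3(C)CCCC(C)(C)C3=CCC2C[Pd]OC(C)=O | intermediate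
20 | 2-{2-[(1R,8aS)-5,5,8a-trimethyl-2-methylidene-1,2,3,5,6,7,8,8a-octahydronaphthalen-1-yl]ethyl}-2-methyl-1,3-dioxolane | CC1(OCCO1)CC[C@H]2[C@]3(C)CCCC(C)(C)C3=CCC2=C | intermediate
21 | C17 acetoxymercurio derivative of 22 | CC1(OCCO1)CC[C@H]2[C@]3(C)CCCC(C)(C)C3=CC[C@@]2(O)C[Hg]OC(C)=O | intermediate
22 | (1S,2S,8aS)-1-[2-(2-methyl-1,3-dioxolan-2-yl)ethyl]-2,5,5,8a-tetramethyl-1,2,3,5,6,7,8,8a-octahydronaphthalen-2-ol | CC1(OCCO1)CC[C@H]2[C@]3(C)CCCC(C)(C)C3=CC[C@]2(C)O | intermediate
23 | C6 alkylborane (drawn as RBH2) | CC1(OCCO1)CC[C@H]2[C@]3(C)CCCC(C)(C)[C@H]3[C@H](B)C[C@]2(C)O | intermediate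
24 | (1R,3S,4S,4aR,8aR)-4-[2-(2-methyl-1,3-dioxolan-2-yl)ethyl]-3,4a,8,8-tetramethyldecahydronaphthalene-1,3-diol | CC1(OCCO1)CC[C@H]2[C@]3(C)CCCC(C)(C)[C@H]3[C@H](O)C[C@]2(C)O | intermediate
25 | 4-[(1S,2S,4R,4aR,8aR)-2,4-dihydroxy-2,5,5,8a-tetramethyldecahydronaphthalen-1-yl]butan-2-one | CC(=O)CC[C@H]1[C@]2(C)CCCC(C)(C)[C@H]2[C@H](O)C[C@]1(C)O | intermediate
26 | trimethyl phosphonoacetate | COC(=O)CP(=O)(OC)OC | starting material
27 | methyl (2E)-5-[(1S,2S,4R,4aR,8aR)-2,4-dihydroxy-2,5,5,8a-tetramethyldecahydronaphthalen-1-yl]-3-methylpent-2-enoate | COC(=O)/C=C(\C)CC[C@H]1[C@]2(C)CCCC(C)(C)[C@H]2[C@H](O)C[C@]1(C)O | target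

## Step count and risks

Total step count: 11. Longest linear sequence: 11 steps (from 1).

**Step 7 (Proposed new method).** The η3‑allyl may stay in the unproductive syn/anti arrangement, be captured as the primary allylic acetate, or the exocyclic olefin may migrate after re‑addition of the palladium hydride. The fallback closes the same bond by the known palladium‑promoted cycloalkenylation of a silyl enol ether (Saegusa–Ito type). It sets out from silyl enol ether 11 and comes back at diol 24. Fluoride cleavage (TBAF, AcOH) gives the aldehyde F1 (C5 epimers), MeMgBr the secondary alcohol F2, Dess–Martin periodinane the methyl ketone F3 and TBSOTf/Et3N the terminal silyl enol ether F4. Pd(OAc)2 (cat.) under O2 in DMSO should then form C7–C8 in the 6‑exo mode and give the β,γ‑unsaturated ketone F5. DBU moves the olefin into conjugation; LDA at −78 °C followed by AcOH protonates C5 from the face opposite to C20 and gives the trans‑fused enone F6. Copper‑catalysed conjugate borylation (CuCl, NaOt‑Bu, B2pin2, MeOH) from that same face gives the boronate F7, NaBO3 the ketol F8, and reduction under thermodynamic control (Na, i‑PrOH) the equatorial C6 alcohol, diol 24.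

**Step 4.** The hindered alkoxide may fragment by retro‑allylation, or chirality transfer may be eroded through boat or oxido‑axial transition states. The fallback reaches ketone 14 without the rearrangement; it sets out from bromide 5 and comes back at ketone 14. Alkylation of the dianion of propargyl alcohol with 5 gives the alkynol F9, Red‑Al the (E)‑allylic alcohol F10 and ClCO2Me/pyridine the carbonate F11. Iridium‑catalysed branched‑selective allylic alkylation ([Ir(cod)Cl]2, a chiral phosphoramidite, KHMDS) of the enolate of 2,2,6‑trimethylcyclohexanone F12 (regiodefined, since only C10 carries hydrogen) with F11 should join C9 to C10, with catalyst control at C9 and the C10 diastereomers to be separated, giving ketone 14.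

**Step 6.** The vinyl Grignard reagent may fail to add to the doubly neopentyl carbonyl group. The fallback uses the smaller, linear acetylide; it sets out from ketone 14 and comes back at acetate 17. Lithium acetylide–ethylenediamine complex in THF/DMSO gives the propargylic alcohol F13, Lindlar semi‑hydrogenation (Pd/CaCO3 poisoned with Pb(OAc)2, quinoline, H2) the tertiary allylic alcohol F14, and n‑BuLi then Ac2O the acetate 17.

## Further compounds

F1 | step 7 | (2S)-2-[(3R)-5-(2-methyl-1,3-dioxolan-2-yl)pent-1-en-3-yl]-2,6,6-trimethylcyclohexane-1-carbaldehyde (C1 epimers) | CC1(OCCO1)CC[C@H](C=C)[C@]1(C)CCCC(C)(C)C1C=O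
F2 | step 7 | 1-{(2S)-2-[(3R)-5-(2-methyl-1,3-dioxolan-2-yl)pent-1-en-3-yl]-2,6,6-trimethylcyclohexyl}ethan-1-ol (epimers) | CC1(OCCO1)CC[C@H](C=C)[C@]1(C)CCCC(C)(C)C1C(C)O
F3 | step 7 | 1-{(2S)-2-[(3R)-5-(2-methyl-1,3-dioxolan-2-yl)pent-1-en-3-yl]-2,6,6-trimethylcyclohexyl}ethan-1-one (C1 epimers) | CC1(OCCO1)CC[C@H](C=C)[C@]1(C)CCCC(C)(C)C1C(C)=O
F4 | step 7 | terminal tert-butyldimethylsilyl enol ether of F3 | CC1(OCCO1)CC[C@H](C=C)[C@]1(C)CCCC(C)(C)C1C(=C)O[Si](C)(C)C(C)(C)C
F5 | step 7 | (4R,4aS)-4-[2-(2-methyl-1,3-dioxolan-2-yl)ethyl]-4a,8,8-trimethyl-3-methylideneoctahydronaphthalen-1(2H)-one (8a epimers) | CC1(OCCO1)CC[C@H]2[C@]3(C)CCCC(C)(C)C3C(=O)CC2=C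
F6 | step 7 | (4R,4aS,8aR)-4-[2-(2-methyl-1,3-dioxolan-2-yl)ethyl]-3,4a,8,8-tetramethyl-4a,5,6,7,8,8a-hexahydronaphthalen-1(4H)-one (trans‑fused) | CC1(OCCO1)CC[C@H]2[C@]3(C)CCCC(C)(C)[C@H]3C(=O)C=C2C
F7 | step 7 | C8 pinacol boronate of the saturated C6 ketone (boron anti to C20) | CC1(OCCO1)CC[C@H]2[C@]3(C)CCCC(C)(C)[C@H]3C(=O)C[C@]2(C)B4OC(C)(C)C(C)(C)O4
F8 | step 7 | (3S,4S,4aS,8aR)-3-hydroxy-4-[2-(2-methyl-1,3-dioxolan-2-yl)ethyl]-3,4a,8,8-tetramethyloctahydronaphthalen-1(2H)-one | CC1(OCCO1)CC[C@H]2[C@]3(C)CCCC(C)(C)[C@H]3C(=O)C[C@]2(C)O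
F9 | step 4 | 5-(2-methyl-1,3-dioxolan-2-yl)pent-2-yn-1-ol | CC1(CCC#CCO)OCCO1
F10 | step 4 | (2E)-5-(2-methyl-1,3-dioxolan-2-yl)pent-2-en-1-ol | CC1(CC/C=C/CO)OCCO1
F11 | step 4 | methyl (2E)-5-(2-methyl-1,3-dioxolan-2-yl)pent-2-en-1-yl carbonate | CC1(CC/C=C/COC(=O)OC)OCCO1
F12 | step 4 | 2,2,6-trimethylcyclohexanone | CC1CCCC(C)(C)C1=O
F13 | step 6 | (2S)-1-ethynyl-2-[(3R)-5-(2-methyl-1,3-dioxolan-2-yl)pent-1-en-3-yl]-2,6,6-trimethylcyclohexan-1-ol (C1 epimers) | CC1(OCCO1)CC[C@H](C=C)[C@]1(C)CCCC(C)(C)C1(O)C#C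
F14 | step 6 | (2S)-1-ethenyl-2-[(3R)-5-(2-methyl-1,3-dioxolan-2-yl)pent-1-en-3-yl]-2,6,6-trimethylcyclohexan-1-ol (C1 epimers) | CC1(OCCO1)CC[C@H](C=C)[C@]1(C)CCCC(C)(C)C1(O)C=C
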